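**Fading product.** X in the winter run, the very flask we are asked about, reaches 8.6% by 5.00 min but stands at 16.3% at 15.0 min, with E still at 83.6%. From 5.00 min on, E lost matches X within the scatter, so we count the charge in these two forms.

all flasks: E 0.026 M

|  | J | Z | remark | time |
|---|---|---|---|---|
| winter | 0.13 M | 0.013 M | the very flask that is asked about, followed so far |  |
| spring | 0.13 M | 0.019 M | run made earlier |  |
| flask | 0.130 M | 0.0130 M |  | 50 min |

| run | time / min | E / % | X / % |
|---|---|---|---|
| winter | 1.00 | 97.1 | 1.7 |
| winter | 3.00 | 92.9 | 5.8 |
| winter | 5.00 | 91.4 | 8.6 |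
| winter | 8.00 | 87.5 | 12.4 |
| winter | 12.0 | 85.7 | 14.7 |
| winter | 15.0 | 83.6 | 16.3 |
| spring | 3.00 | 93.3 | 5.2 |
| spring | 10.0 | 87.3 | 11.3 |
| spring | 20.0 | 83.8 | 17.0 |
| spring | 25.0 | 82.6 | 18.1 |
| spring | 40.0 | 79.8 | 19.1 |
| spring | 50.0 | 78.9 | 21.8 |

(standard deviation of a reading: 0.5 percentage points)

- part of the E that has reacted at 50 min
- share of the unused J that is free and not bound as D, at 50 min

- the earlier runs do not show how much of J is bound; that part of a forecast is a guess

**First rung.** The early winter readings give a start rate of 0.0193 min⁻¹ as a fraction of the charge. Between 5.00 min and 15.0 min, X gains 7.01% of the charge per unit of ln t. So we take the rate as falling as one over time, which leaves a fraction τ/(τ+t) of the start rate running. We call that gain divided by the start rate the fade time τ, 3.63 min, the first half-life of a second-order loss.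

**Second rung.** Read as a first-order loss of E, the start rate gives a half-life of 35.9 min, ten times the fade time. So we read the rate as fading sooner than E. That fits J, in excess, pairing off with itself, and then τ/(τ+t) is also the fraction of J left.

**Our reckoning.** Summing the fading rate from 15.0 min to 50 min adds 7.41%, so we commit to 23.7% reacted, with 6.76% of J left. The runs do not show how much of that J is bound, so we give no figure for it.

**The forecast.** The forecast gives 24% (22% to 26.5%) reacted and 92% (78% to 99%) free, reading “a reversible reaction with Z acting like a co-product”.

**The flask.** It gives 23.5% reacted, with >99.9% of the unused J free.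

    E + J + Q → X + 2 Q (k = 2.60 L² mol⁻² s⁻¹)
    E + J → X + Q (k = 0.00270 L mol⁻¹ s⁻¹)
    J + Q ⇌ D, settled at all times (K = 3.60 L mol⁻¹)
    Z + Q → L (k = 0.760 L mol⁻¹ s⁻¹)
    2 J → G (k = 0.0180 L mol⁻¹ s⁻¹)

**The reason.** X stops short because J pairs off into G: with that step taken out of the run, the part reacted goes from 23.5% to 99.7%. The fade time said 6.76% of J left at 50.0 min, and the flask holds 5.97%. In the neighbour flask with E cut to 0.0065 M, the same fade time says the same, and J stands at 6.49%.

(The runs are calculated with made-up constants.)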